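**Plan**
- Retrosynthetic cuts, in order: the C6–prenyl bond (aromatic Claisen from O5 to C6), the C3–O bond (from a C3 acetyl group, Baeyer–Villiger), the C2–C3 bond (ring C), the C3=C4 bond (Wittig) and the O1–CH2 bond (Mitsunobu), back to 2,4,6-trihydroxybenzaldehyde and 3,4-dihydroxybenzaldehyde.
- Forward: the ring B benzyl alcohol is joined to ring A through O1, C3 and its acetyl group are added as an enone, and ring C is closed last by a redox-neutral 1,5-hydride shift/cyclisation that forms C2–C3.
- Enabling feature: the C2–H bond is benzylic to the para-oxygenated ring B and α to O1, hence hydridic, and lies 1,5 to C4 across O1–C8a–C4a. C4 of the target is a CH2 that needs exactly this hydrogen, and the acetyl group that activates C4=C3 is a masked C3–OH.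
- Stereochemistry: C2 comes from the chiral primary amine catalyst in the ring closure; C3 is set trans to the C2 aryl group in the same transition state and at an epimerisable α-position, then carried into C3–O with retention.
- The prenyl group is added after all oxidations, by a shift from O5 to C6, the only free ortho position.

Key step: step 7

Abbreviations and numbering: TBS = tert-butyldimethylsilyl, TIPS = triisopropylsilyl, Piv = pivaloyl (2,2-dimethylpropanoyl); flavan numbering (O1, C2, C3, C4, C4a–C8a) with ring A (phloroglucinol ring), ring B (catechol ring) and ring C (pyran ring).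

Assumption: the sense of induction of the amine catalyst in step 7 cannot be predicted with certainty; the route is written for the pseudo-enantiomer that gives ketone 12.

**Route**

Step 1
Reactants: 1 3,4-dihydroxybenzaldehyde
Product: 2 3,4-bis(tert-butyldimethylsilyloxy)benzaldehyde
Conditions: TBSCl (2.3 equiv), imidazole, DMF, rt
Reagents that add atoms: tert-butyldimethylsilyl chloride, CC(C)(C)[Si](C)(C)Cl
Why: Imidazole-promoted silyl ether formation protects both phenols as groups that keep ring B electron-rich, carry no hydridic C–H and can be removed at the end without acid or hydrogenation.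

Step 2
Reactants: 2 3,4-bis(tert-butyldimethylsilyloxy)benzaldehyde
Product: 3 [3,4-bis(tert-butyldimethylsilyloxy)phenyl]methanol
Conditions: NaBH4, THF/MeOH, 0 °C
Reagents that add atoms: none
Why: Borohydride reduction of the aldehyde gives the primary benzylic alcohol that will supply C2 and ring B, and aryl silyl ethers should survive a short exposure to cold NaBH4.

Step 3
Reactants: 4 2,4,6-trihydroxybenzaldehyde
Product: 5 2,6-dihydroxy-4-(triisopropylsilyloxy)benzaldehyde
Conditions: TIPSCl (1.05 equiv), imidazole, DMF, −20 → 0 °C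
Reagents that add atoms: triisopropylsilyl chloride, CC(C)[Si](Cl)(C(C)C)C(C)C
Why: Site-selective silylation should take the 4-hydroxyl first, because it is para to the formyl group (most acidic) and is the only one neither hydrogen-bonded to nor flanked by CHO, which the bulky silyl chloride reinforces.

Step 4
Reactants: 5 2,6-dihydroxy-4-(triisopropylsilyloxy)benzaldehyde; 3 [3,4-bis(tert-butyldimethylsilyloxy)phenyl]methanol
Product: 6 2-{[3,4-bis(tert-butyldimethylsilyloxy)phenyl]methoxy}-6-hydroxy-4-(triisopropylsilyloxy)benzaldehyde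
Conditions: PPh3, DIAD, THF, 0 °C → rt (5 in 1.2-fold excess)
Reagents that add atoms: none
Why: Mitsunobu etherification of one of the two equivalent ortho phenols forms the O1–CH2 bond under neutral conditions that spare the aryl silyl ethers, and the remaining hydroxyl, held in a hydrogen bond to the formyl group, should react more slowly and so limit double etherification.

Step 5
Reactants: 6 2-{[3,4-bis(tert-butyldimethylsilyloxy)phenyl]methoxy}-6-hydroxy-4-(triisopropylsilyloxy)benzaldehyde
Product: 7 3-{[3,4-bis(tert-butyldimethylsilyloxy)phenyl]methoxy}-2-formyl-5-(triisopropylsilyloxy)phenyl pivalate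
Conditions: PivCl, Et3N, DMAP (10 mol %), CH2Cl2, 0 °C → rt
Reagents that add atoms: pivaloyl chloride, CC(C)(C)C(=O)Cl
Why: DMAP-catalysed acylation caps the future O5 as a pivalate, which has no hydridic C–H, resists aminolysis by the catalyst of step 7, lowers the donor strength of ring A toward the enone and can later be removed reductively beside the silyl ethers.

Step 6
Reactants: 7 3-{[3,4-bis(tert-butyldimethylsilyloxy)phenyl]methoxy}-2-formyl-5-(triisopropylsilyloxy)phenyl pivalate
Product: 8 3-{[3,4-bis(tert-butyldimethylsilyloxy)phenyl]methoxy}-2-[(E)-3-oxobut-1-en-1-yl]-5-(triisopropylsilyloxy)phenyl pivalate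
Conditions: Ph3P=CHC(O)CH3 (1.5 equiv), PhMe, 100 °C
Reagents that add atoms: 1-(triphenylphosphoranylidene)propan-2-one, CC(=O)C=P(c1ccccc1)(c1ccccc1)c1ccccc1
Why: Wittig olefination with the stabilised acetonyl ylide should give the (E)-enone, adding C3 and the acetyl group that serves both as the acceptor-activating group and as the masked C3 hydroxyl.

Step 7
Reactants: 8 3-{[3,4-bis(tert-butyldimethylsilyloxy)phenyl]methoxy}-2-[(E)-3-oxobut-1-en-1-yl]-5-(triisopropylsilyloxy)phenyl pivalate
Product: 12 (2S,3S)-3-acetyl-2-[3,4-bis(tert-butyldimethylsilyloxy)phenyl]-7-(triisopropylsilyloxy)chroman-5-yl pivalate (2,3-trans), via iminium ion 9 (not isolated), via oxocarbenium–enamine 10 (not isolated), via cyclised iminium ion 11 (not isolated)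
Conditions: 9-amino-9-deoxy-epi-quinidine or 9-amino-9-deoxy-epi-quinine (20 mol %, whichever of the two gives the (2S,3S) ketone), CF3CO2H (40 mol %), PhMe, 60 °C
Reagents that add atoms: none
Why: Proposed new method: the primary amine condenses with the enone to iminium ion 9, whose β-carbon (C4) takes the hydridic C2–H of the aryl benzyl ether through a six-membered 1,5-hydride-shift transition state to give oxocarbenium–enamine 10; the enamine carbon C3 then adds to the oxocarbenium carbon C2, and hydrolysis of iminium ion 11 releases 12 and the catalyst. The closest known reaction types are the iminium-catalysed 1,5-hydride transfer/ring closure of ortho-amino cinnamaldehydes and of ether-tethered enals, and the Lewis-acid internal redox cyclisation of aryl benzyl ethers onto alkylidene malonates to give 2-arylchromans; an enantioselective amine-catalysed version with an aryl benzyl ether donor and an enone acceptor is not established. Ring C closes in a 6-(enolexo)-endo-trig mode, the exocyclic enamine carbon attacking the endocyclic O1=C2 oxocarbenium. C2 is set by the enamine face left open by the chiral amine, relayed through a chair-like transition state with ring B pseudo-equatorial on the (E)-oxocarbenium; C3 is formed in the same transition state and, being α to the C=N/C=O group, should settle trans to the C2 aryl group. The step needs hydride donation from the O1–CH2 group only and no loss of the benzyl group: the O5 pivalate and the silyl ethers offer no hydridic C–H 1,5 to C4, the ring B silyloxy groups stabilise the oxocarbenium, and the weak acid loading and absence of free phenols should hold back solvolysis of 10 and oxa-Michael pathways.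

Step 8
Reactants: 12 (2S,3S)-3-acetyl-2-[3,4-bis(tert-butyldimethylsilyloxy)phenyl]-7-(triisopropylsilyloxy)chroman-5-yl pivalate
Product: 13 (2R,3S)-3-acetoxy-2-[3,4-bis(tert-butyldimethylsilyloxy)phenyl]-7-(triisopropylsilyloxy)chroman-5-yl pivalate
Conditions: mCPBA (3 equiv), CH2Cl2, rt → 40 °C
Reagents that add atoms: 3-chloroperoxybenzoic acid, OOC(=O)c1cccc(Cl)c1
Why: In this Baeyer–Villiger oxidation the secondary C3 migrates in preference to methyl with retention of configuration, so the trans relationship from step 7 is carried into the C3–O bond; no alkene is yet present, and loss of the ketone removes the retro-oxa-Michael risk to C2.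

Step 9
Reactants: 13 (2R,3S)-3-acetoxy-2-[3,4-bis(tert-butyldimethylsilyloxy)phenyl]-7-(triisopropylsilyloxy)chroman-5-yl pivalate
Product: 14 (2R,3S)-2-[3,4-bis(tert-butyldimethylsilyloxy)phenyl]-7-(triisopropylsilyloxy)chroman-3,5-diol
Conditions: i-Bu2AlH (6 equiv), CH2Cl2, −78 → 0 °C; aqueous potassium sodium tartrate
Reagents that add atoms: none
Why: Reductive ester cleavage frees O3–H and O5–H while the three aryl silyl ethers, inert to the hydride, stay in place and no stereocentre is touched.

Step 10
Reactants: 14 (2R,3S)-2-[3,4-bis(tert-butyldimethylsilyloxy)phenyl]-7-(triisopropylsilyloxy)chroman-3,5-diol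
Product: 15 (2R,3S)-2-[3,4-bis(tert-butyldimethylsilyloxy)phenyl]-5-[(2-methylbut-3-en-2-yl)oxy]-7-(triisopropylsilyloxy)chroman-3-ol
Conditions: Pd(PPh3)4 (5 mol %), tert-butyl 2-methylbut-3-en-2-yl carbonate (1.5 equiv), THF, 0 °C → rt
Reagents that add atoms: tert-butyl 2-methylbut-3-en-2-yl carbonate, C=CC(C)(C)OC(=O)OC(C)(C)C
Why: In this Tsuji–Trost-type decarboxylative allylic etherification, zerovalent palladium ionises the tertiary carbonate and the phenol at O5, far more acidic than the C3 alcohol, should attack the dimethyl-substituted terminus of the π-allyl complex to give the tertiary (reverse-prenyl) aryl ether.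

Step 11
Reactants: 15 (2R,3S)-2-[3,4-bis(tert-butyldimethylsilyloxy)phenyl]-5-[(2-methylbut-3-en-2-yl)oxy]-7-(triisopropylsilyloxy)chroman-3-ol
Product: 17 (2R,3S)-2-[3,4-bis(tert-butyldimethylsilyloxy)phenyl]-6-(3-methylbut-2-en-1-yl)-7-(triisopropylsilyloxy)chroman-3,5-diol, via C6-prenyl cyclohexadienone 16 (not isolated)
Conditions: xylenes, 130 °C (degassed, sealed tube)
Reagents that add atoms: none
Why: In this aromatic Claisen rearrangement the [3,3] shift from O5 can end productively only at C6, since the other ortho carbon (C4a) is substituted; the allyl inversion turns the 1,1-dimethylallyl ether into the linear prenyl group, and tautomerisation of dienone 16 restores the phenol, so C8 is not reached.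

Step 12
Reactants: 17 (2R,3S)-2-[3,4-bis(tert-butyldimethylsilyloxy)phenyl]-6-(3-methylbut-2-en-1-yl)-7-(triisopropylsilyloxy)chroman-3,5-diol
Product: 18 6-prenylcatechin, (2R,3S)-2-(3,4-dihydroxyphenyl)-6-(3-methylbut-2-en-1-yl)chroman-3,5,7-triol
Conditions: Bu4NF (3.5 equiv), AcOH (3.5 equiv), THF, 0 °C → rt, argon
Reagents that add atoms: none
Why: Fluoride cleaves the three aryl silyl ethers while acetic acid buffers the phenoxides, so the catechol, the C2 stereocentre and the prenyl alkene should see neither strong base nor acid.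

**Compound list**
1 | 3,4-dihydroxybenzaldehyde | O=Cc1ccc(O)c(O)c1 | starting material
2 | 3,4-bis(tert-butyldimethylsilyloxy)benzaldehyde | O=Cc1ccc(O[Si](C)(C)C(C)(C)C)c(O[Si](C)(C)C(C)(C)C)c1 | intermediate
3 | [3,4-bis(tert-butyldimethylsilyloxy)phenyl]methanol | OCc1ccc(O[Si](C)(C)C(C)(C)C)c(O[Si](C)(C)C(C)(C)C)c1 | intermediate
4 | 2,4,6-trihydroxybenzaldehyde | O=Cc1c(O)cc(O)cc1O | starting material
5 | 2,6-dihydroxy-4-(triisopropylsilyloxy)benzaldehyde | O=Cc1c(O)cc(O[Si](C(C)C)(C(C)C)C(C)C)cc1O | intermediate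
6 | 2-{[3,4-bis(tert-butyldimethylsilyloxy)phenyl]methoxy}-6-hydroxy-4-(triisopropylsilyloxy)benzaldehyde | O=Cc1c(O)cc(O[Si](C(C)C)(C(C)C)C(C)C)cc1OCc1ccc(O[Si](C)(C)C(C)(C)C)c(O[Si](C)(C)C(C)(C)C)c1 | intermediate
7 | 3-{[3,4-bis(tert-butyldimethylsilyloxy)phenyl]methoxy}-2-formyl-5-(triisopropylsilyloxy)phenyl pivalate | O=Cc1c(OC(=O)C(C)(C)C)cc(O[Si](C(C)C)(C(C)C)C(C)C)cc1OCc1ccc(O[Si](C)(C)C(C)(C)C)c(O[Si](C)(C)C(C)(C)C)c1 | intermediate
8 | 3-{[3,4-bis(tert-butyldimethylsilyloxy)phenyl]methoxy}-2-[(E)-3-oxobut-1-en-1-yl]-5-(triisopropylsilyloxy)phenyl pivalate | CC(=O)/C=C/c1c(OC(=O)C(C)(C)C)cc(O[Si](C(C)C)(C(C)C)C(C)C)cc1OCc1ccc(O[Si](C)(C)C(C)(C)C)c(O[Si](C)(C)C(C)(C)C)c1 | intermediate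
9 | iminium ion of enone 8 on the primary amino group of the 9-amino-9-deoxy-epi-cinchona alkaloid (E-alkene, trifluoroacetate counter-ion omitted; catalyst drawn without its configuration in 9–11) | CC(/C=C/c1c(OC(=O)C(C)(C)C)cc(O[Si](C(C)C)(C(C)C)C(C)C)cc1OCc1ccc(O[Si](C)(C)C(C)(C)C)c(O[Si](C)(C)C(C)(C)C)c1)=[NH+]C(c1ccnc2ccc(OC)cc12)C1CC2CCN1CC2C=C | intermediate (not isolated)
10 | oxocarbenium–enamine formed by 1,5-hydride shift: C4 is CH2, C3 is the enamine carbon, O1=C2 carries the positive charge | CC(NC(c1ccnc2ccc(OC)cc12)C1CC2CCN1CC2C=C)=CCc1c(OC(=O)C(C)(C)C)cc(O[Si](C(C)C)(C(C)C)C(C)C)cc1[O+]=Cc1ccc(O[Si](C)(C)C(C)(C)C)c(O[Si](C)(C)C(C)(C)C)c1 | intermediate (not isolated)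
11 | cyclised iminium ion: catalyst-bound form of 12, with the same 2,3-trans configuration at C2 and C3 | CC(=[NH+]C(c1ccnc2ccc(OC)cc12)C1CC2CCN1CC2C=C)[C@H]1Cc2c(OC(=O)C(C)(C)C)cc(O[Si](C(C)C)(C(C)C)C(C)C)cc2O[C@@H]1c1ccc(O[Si](C)(C)C(C)(C)C)c(O[Si](C)(C)C(C)(C)C)c1 | intermediate (not isolated)
12 | (2S,3S)-3-acetyl-2-[3,4-bis(tert-butyldimethylsilyloxy)phenyl]-7-(triisopropylsilyloxy)chroman-5-yl pivalate (2,3-trans) | CC(=O)[C@H]1Cc2c(OC(=O)C(C)(C)C)cc(O[Si](C(C)C)(C(C)C)C(C)C)cc2O[C@@H]1c1ccc(O[Si](C)(C)C(C)(C)C)c(O[Si](C)(C)C(C)(C)C)c1 | intermediate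
13 | (2R,3S)-3-acetoxy-2-[3,4-bis(tert-butyldimethylsilyloxy)phenyl]-7-(triisopropylsilyloxy)chroman-5-yl pivalate | CC(=O)O[C@H]1Cc2c(OC(=O)C(C)(C)C)cc(O[Si](C(C)C)(C(C)C)C(C)C)cc2O[C@@H]1c1ccc(O[Si](C)(C)C(C)(C)C)c(O[Si](C)(C)C(C)(C)C)c1 | intermediate
14 | (2R,3S)-2-[3,4-bis(tert-butyldimethylsilyloxy)phenyl]-7-(triisopropylsilyloxy)chroman-3,5-diol | O[C@H]1Cc2c(O)cc(O[Si](C(C)C)(C(C)C)C(C)C)cc2O[C@@H]1c1ccc(O[Si](C)(C)C(C)(C)C)c(O[Si](C)(C)C(C)(C)C)c1 | intermediate
15 | (2R,3S)-2-[3,4-bis(tert-butyldimethylsilyloxy)phenyl]-5-[(2-methylbut-3-en-2-yl)oxy]-7-(triisopropylsilyloxy)chroman-3-ol | C=CC(C)(C)Oc1cc(O[Si](C(C)C)(C(C)C)C(C)C)cc2c1C[C@H](O)[C@@H](c1ccc(O[Si](C)(C)C(C)(C)C)c(O[Si](C)(C)C(C)(C)C)c1)O2 | intermediate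
16 | (2R,3S)-2-[3,4-bis(tert-butyldimethylsilyloxy)phenyl]-3-hydroxy-6-(3-methylbut-2-en-1-yl)-7-(triisopropylsilyloxy)-3,4-dihydro-2H-chromen-5(6H)-one (Claisen dienone, C6 epimers) | CC(C)=CCC1C(O[Si](C(C)C)(C(C)C)C(C)C)=CC2=C(C1=O)C[C@H](O)[C@@H](c1ccc(O[Si](C)(C)C(C)(C)C)c(O[Si](C)(C)C(C)(C)C)c1)O2 | intermediate (not isolated)
17 | (2R,3S)-2-[3,4-bis(tert-butyldimethylsilyloxy)phenyl]-6-(3-methylbut-2-en-1-yl)-7-(triisopropylsilyloxy)chroman-3,5-diol | CC(C)=CCc1c(O[Si](C(C)C)(C(C)C)C(C)C)cc2c(c1O)C[C@H](O)[C@@H](c1ccc(O[Si](C)(C)C(C)(C)C)c(O[Si](C)(C)C(C)(C)C)c1)O2 | intermediate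
18 | 6-prenylcatechin, (2R,3S)-2-(3,4-dihydroxyphenyl)-6-(3-methylbut-2-en-1-yl)chroman-3,5,7-triol | CC(C)=CCc1c(O)cc2c(c1O)C[C@H](O)[C@@H](c1ccc(O)c(O)c1)O2 | target

**Step count**
Total: 12 steps. Longest linear sequence: 11 steps (1 → 2 → 3 → 6 → 7 → 8 → 12 → 13 → 14 → 15 → 17 → 18; ring A enters at step 4 after one step of its own).

**Steps most likely to fail, with fallbacks**

Step 7 (Proposed new method). What may go wrong:
- hydride transfer from an aryl-ether C–H to an iminium ion that is deactivated by the electron-rich ring A may be too slow;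
- the oxocarbenium stage may be intercepted by water, with loss of the benzyl group;
- the β-aryloxy ketone may reopen through its enamine (retro-oxa-Michael) and erode the C2 configuration;
- facial control by the amine may be poor.

Fallback, in the established racemic mode of this reaction: starting from 8, Lewis-acid internal redox cyclisation with Sc(OTf)3 (10 mol %) in 1,2-dichloroethane at 60 °C should give the racemic 2,3-trans ketone, that is 12 together with its mirror image, (2R,3R)-3-acetyl-2-[3,4-bis(tert-butyldimethylsilyloxy)phenyl]-7-(triisopropylsilyloxy)chroman-5-yl pivalate F1. Preparative HPLC on a chiral stationary phase (amylose tris(3,5-dimethylphenylcarbamate)) then separates the enantiomers, and the route is rejoined at 12.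

Step 4. What may go wrong: both ortho hydroxyls of 5 are equivalent, so double etherification and a statistical mixture may result, and the electron-rich benzylic oxyphosphonium may ionise and alkylate ring A on carbon. Fallback: starting from 5, the two phenols are differentiated by acylation first. One equivalent of PivCl with Et3N in CH2Cl2 at −40 °C should give 2-formyl-3-hydroxy-5-(triisopropylsilyloxy)phenyl pivalate F2, in which a single phenol is left. Mitsunobu etherification of that phenol with 3 (PPh3, DIAD, THF) gives 7 directly, where the route is rejoined.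

Step 10. What may go wrong: the phenoxide may attack the unsubstituted terminus of the π-allyl complex (linear O-prenyl ether) or the complex may alkylate ring A on carbon. Fallback: starting from 14, copper-catalysed propargylic etherification with 3-chloro-3-methylbut-1-yne, CuCl2 (1 mol %) and DBU in MeCN at 0 °C should give (2R,3S)-2-[3,4-bis(tert-butyldimethylsilyloxy)phenyl]-5-[(2-methylbut-3-yn-2-yl)oxy]-7-(triisopropylsilyloxy)chroman-3-ol F3, where only the tertiary ether can form. Semi-hydrogenation of the alkyne (H2, Pd/CaCO3 poisoned with Pb(OAc)2, quinoline, EtOAc) then gives 15, where the route is rejoined.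

**Further compounds**
F1 | step 7 | (2R,3R)-3-acetyl-2-[3,4-bis(tert-butyldimethylsilyloxy)phenyl]-7-(triisopropylsilyloxy)chroman-5-yl pivalate (enantiomer of 12) | CC(=O)[C@@H]1Cc2c(OC(=O)C(C)(C)C)cc(O[Si](C(C)C)(C(C)C)C(C)C)cc2O[C@H]1c1ccc(O[Si](C)(C)C(C)(C)C)c(O[Si](C)(C)C(C)(C)C)c1
F2 | step 4 | 2-formyl-3-hydroxy-5-(triisopropylsilyloxy)phenyl pivalate | O=Cc1c(O)cc(O[Si](C(C)C)(C(C)C)C(C)C)cc1OC(=O)C(C)(C)C
F3 | step 10 | (2R,3S)-2-[3,4-bis(tert-butyldimethylsilyloxy)phenyl]-5-[(2-methylbut-3-yn-2-yl)oxy]-7-(triisopropylsilyloxy)chroman-3-ol | C#CC(C)(C)Oc1cc(O[Si](C(C)C)(C(C)C)C(C)C)cc2c1C[C@H](O)[C@@H](c1ccc(O[Si](C)(C)C(C)(C)C)c(O[Si](C)(C)C(C)(C)C)c1)O2
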